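Ring B is read as a disguised naphthalene-1,3-diol. The 3-hydroxy-4-keto unit (C3/C4) is the 1,2-transposed form of a 4-hydroxy-3-keto unit, so C1 and C4 on benzenoid ring A (at C8a and C4a) map onto the ester and benzylic carbons of an orsellinate, and C2–C3 onto an acetate. The key step is a tandem Claisen–Dieckmann condensation of the side-chain-bearing toluate carbanion with methyl acetate, which forms C4–C3 and C1–C2 in one operation. Asymmetric C4 hydroxylation, anti C2 methylation of the 2-chloro-1,3-dione and a suprafacial α-ketol shift of the side chain from C4 to C3 then set both stereocentres.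

Key step: step 7

Remark: locants follow the biogenetic numbering (C1 = carbonyl peri to O8, C2 = C(CH3)Cl, C3 = carbinol carbon, C4 = second carbonyl; CIP descriptors refer to these atoms), R* is the (4E)-5,9-dimethyl-2-(propan-2-ylidene)deca-4,8-dien-1-yl side chain, and the antipode of the chiral ligand in step 9 is assumed to be chosen so that the 4S carbinol results.

Step 1
Reactants: 1 triethyl phosphonoacetate; 2 geranyl bromide
Product: 3 ethyl (4E)-2-(diethoxyphosphoryl)-5,9-dimethyldeca-4,8-dienoate (racemic)
Conditions: NaH, THF–DMF, 0 °C; then 2, 0 → 23 °C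
Reagents that add atoms: none
Why: C-alkylation of the sodium phosphonoacetate carbanion by the primary allylic bromide is an SN2 reaction at C1 of the geranyl unit and leaves the E alkene untouched.

Step 2
Reactants: 3 phosphonate; 4 acetone
Product: 5 ethyl (4E)-5,9-dimethyl-2-(propan-2-ylidene)deca-4,8-dienoate
Conditions: NaH, THF; acetone (excess), 65 °C
Reagents that add atoms: none
Why: Horner–Wadsworth–Emmons olefination of acetone by the α-substituted phosphonate anion should give the tetrasubstituted enoate, and since both β-substituents are methyl no alkene geometry has to be controlled.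

Step 3
Reactants: 5 enoate
Product: 6 (4E)-5,9-dimethyl-2-(propan-2-ylidene)deca-4,8-dien-1-ol
Conditions: DIBAL-H (2.2 equiv), CH2Cl2, −78 → 0 °C; Rochelle salt
Reagents that add atoms: none
Why: 1,2-reduction of the α,β-unsaturated ester with DIBAL-H gives the allylic alcohol and does not touch the isolated alkenes.

Step 4
Reactants: 6 allylic alcohol
Product: 7 (4E)-1-bromo-5,9-dimethyl-2-(propan-2-ylidene)deca-4,8-diene
Conditions: CBr4, PPh3, CH2Cl2, 0 °C
Reagents that add atoms: carbon tetrabromide, BrC(Br)(Br)Br
Why: Appel bromination displaces the oxyphosphonium at the primary CH2 by SN2, and the primary bromide is also the thermodynamically preferred allylic isomer.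

Step 5
Reactants: 8 methyl orsellinate (methyl 2,4-dihydroxy-6-methylbenzoate)
Product: 9 methyl 2,4-bis(methoxymethoxy)-6-methylbenzoate
Conditions: NaH (2.5 equiv), MOMCl (2.5 equiv), DMF, 0 → 23 °C
Reagents that add atoms: chloromethyl methyl ether, COCCl
Why: Williamson etherification of both phenoxides (NaH is needed for the hydrogen-bonded 2-OH) gives MOM acetals that are inert to the later carbanion chemistry.

Step 6
Reactants: 9 toluate; 7 allylic bromide
Product: 10 methyl 2-[(5E)-6,10-dimethyl-3-(propan-2-ylidene)undeca-5,9-dien-1-yl]-4,6-bis(methoxymethoxy)benzoate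
Conditions: LDA (1.1 equiv), THF, −78 °C; then 7, −78 → −40 °C
Reagents that add atoms: none
Why: Lateral lithiation of the o-toluate gives the ester-stabilised benzylic carbanion, which is alkylated by the allylic bromide in an SN2 reaction at its CH2 terminus.

Step 7
Reactants: 10 alkylated toluate; 11 methyl acetate
Product: 13 4-R*-6,8-bis(methoxymethoxy)naphthalene-1,3-diol, via keto ester enolate 12 (not isolated)
Conditions: LDA (3.3 equiv), THF, −78 °C; MeOAc (1.2 equiv), −78 → 0 °C; AcOH quench, Ar
Reagents that add atoms: none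
Why: LDA regenerates the ester-stabilised benzylic carbanion of 10 (now at the secondary ArCH position), which attacks methyl acetate and expels methoxide in a Claisen condensation to give keto ester 12 as its enolate, forming the C4–C3 bond; under the excess amide base the enolates of 12 interconvert and the methyl-side enolate attacks the adjacent aryl ester in a Dieckmann-type intramolecular Claisen condensation, forming the C1–C2 bond, after which loss of methoxide and enolisation give the aromatic diol as its doubly deprotonated salt. The closest known reaction type is the polyketide-style tandem acylation–cyclisation of laterally lithiated o-toluates to naphthalene-1,3-diols, the ester counterpart of the Staunton–Weinreb annulation. The one ring formed closes in a 6-(enolendo)-exo-trig mode. No stereocentre is created, because the transient benzylic centre of 12 is erased on aromatisation. The step needs carbon rather than oxygen acylation in the ring closure (naphthalenediol, not isocoumarin) and an unambiguous regiochemistry: the first is secured by the aprotic, strongly basic medium in which the C-acylated product is trapped as a stable diketonate, the second by the substrate itself, since the ester carbon can only become C1 and the side-chain-bearing benzylic carbon only C4.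

Step 8
Reactants: 13 naphthalene-1,3-diol
Product: 14 2-chloro-4-R*-6,8-bis(methoxymethoxy)naphthalene-1,3-diol
Conditions: NCS (1.0 equiv), THF, −78 → 0 °C, Ar
Reagents that add atoms: N-chlorosuccinimide, O=C1CCC(=O)N1Cl
Why: Electrophilic aromatic chlorination should occur at C2, the only unsubstituted position of ring B and the one activated by both flanking hydroxyls, and rearomatisation keeps the reaction at the monochloride with one equivalent of reagent.

Step 9
Reactants: 14 chloro diol
Product: 15 (4S)-2-chloro-3,4-dihydroxy-4-R*-6,8-bis(methoxymethoxy)naphthalen-1(4H)-one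
Conditions: Sc(OTf)3 (10 mol %), chiral N,N′-dioxide ligand (10 mol %), 3-phenyl-2-(phenylsulfonyl)oxaziridine (1.2 equiv), 4 Å MS, CH2Cl2, −20 °C
Reagents that add atoms: 3-phenyl-2-(phenylsulfonyl)-1,2-oxaziridine, O=S(=O)(N1OC1c1ccccc1)c1ccccc1
Why: This is a catalytic enantioselective hydroxylative dearomatisation of a 1-alkyl-2-naphthol-type substrate, in which the scandium-bound naphtholate is hydroxylated by the oxaziridine at the alkyl-bearing C4 (C2 is blocked by chlorine) and the chiral N,N′-dioxide–Sc(III) complex shields one face of the planar ring, so the C4 carbinol centre should form in the S configuration under catalyst control.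

Step 10
Reactants: 15 chloro enol
Product: 16 (2S,4S)-2-chloro-4-hydroxy-2-methyl-4-R*-6,8-bis(methoxymethoxy)naphthalene-1,3(2H,4H)-dione
Conditions: MeI (5 equiv), K2CO3 (1.5 equiv), acetone, 0 → 23 °C
Reagents that add atoms: iodomethane, CI
Why: C-methylation of the 2-chloro-1,3-diketonate by the soft electrophile MeI sets the C2 quaternary centre, the electrophile approaching the planar enolate anti to the bulky C4 side chain (1,3-substrate control, the small C4 hydroxyl lying on the attacked face), so that CH3 ends cis to the C4 hydroxyl and Cl cis to the side chain.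

Step 11
Reactants: 16 α-ketol
Product: 17 (2R,3S)-2-chloro-3-hydroxy-2-methyl-3-R*-6,8-bis(methoxymethoxy)-2,3-dihydronaphthalene-1,4-dione
Conditions: toluene, 110 °C
Reagents that add atoms: none
Why: In this thermal α-ketol (acyloin) rearrangement the allylic CH2 of the side chain shifts suprafacially from the C4 carbinol to the C3 carbonyl on the face it already occupies, so the C4 configuration is transferred stereospecifically to C3 while C2 is untouched, the driving force being conversion of the isolated 1,3-dione into an aryl-conjugated 1,4-dione.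

Step 12
Reactants: 17 bis-MOM ether
Product: 18 (2R,3S)-2-chloro-3,6,8-trihydroxy-2-methyl-3-R*-2,3-dihydronaphthalene-1,4-dione (target)
Conditions: HCl (1.25 M in MeOH), THF, 0 → 23 °C
Reagents that add atoms: none
Why: Acid-catalysed acetal exchange with methanol removes both aryl MOM groups under conditions mild enough for the tertiary α-chloro ketone, the tertiary α-ketol (no α-hydrogen for dehydration or epimerisation) and the tri- and tetrasubstituted alkenes.

Compound list
1 | triethyl phosphonoacetate | CCOC(=O)CP(=O)(OCC)OCC | starting material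
2 | geranyl bromide, (2E)-1-bromo-3,7-dimethylocta-2,6-diene | CC(C)=CCC/C(C)=C/CBr | starting material
3 | ethyl (4E)-2-(diethoxyphosphoryl)-5,9-dimethyldeca-4,8-dienoate (racemic) | CCOC(=O)C(C/C=C(\C)CCC=C(C)C)P(=O)(OCC)OCC | intermediate
4 | acetone | CC(C)=O | starting material
5 | ethyl (4E)-5,9-dimethyl-2-(propan-2-ylidene)deca-4,8-dienoate | CCOC(=O)C(C/C=C(\C)CCC=C(C)C)=C(C)C | intermediate
6 | (4E)-5,9-dimethyl-2-(propan-2-ylidene)deca-4,8-dien-1-ol | OCC(C/C=C(\C)CCC=C(C)C)=C(C)C | intermediate
7 | (4E)-1-bromo-5,9-dimethyl-2-(propan-2-ylidene)deca-4,8-diene | BrCC(C/C=C(\C)CCC=C(C)C)=C(C)C | intermediate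
8 | methyl orsellinate (methyl 2,4-dihydroxy-6-methylbenzoate) | COC(=O)c1c(C)cc(O)cc1O | starting material
9 | methyl 2,4-bis(methoxymethoxy)-6-methylbenzoate | COCOc1cc(C)c(C(=O)OC)c(OCOC)c1 | intermediate
10 | methyl 2-[(5E)-6,10-dimethyl-3-(propan-2-ylidene)undeca-5,9-dien-1-yl]-4,6-bis(methoxymethoxy)benzoate | COCOc1cc(CCC(C/C=C(\C)CCC=C(C)C)=C(C)C)c(C(=O)OC)c(OCOC)c1 | intermediate
11 | methyl acetate | COC(C)=O | starting material
12 | methyl 2-[(7E)-8,12-dimethyl-2-oxo-5-(propan-2-ylidene)trideca-7,11-dien-3-yl]-4,6-bis(methoxymethoxy)benzoate (racemic; present as its lithium enolate) | COCOc1cc(C(CC(C/C=C(\C)CCC=C(C)C)=C(C)C)C(C)=O)c(C(=O)OC)c(OCOC)c1 | intermediate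
13 | 4-[(4E)-5,9-dimethyl-2-(propan-2-ylidene)deca-4,8-dien-1-yl]-6,8-bis(methoxymethoxy)naphthalene-1,3-diol | Oc1cc(O)c(CC(C/C=C(\C)CCC=C(C)C)=C(C)C)c2cc(OCOC)cc(OCOC)c12 | intermediate
14 | 2-chloro-4-[(4E)-5,9-dimethyl-2-(propan-2-ylidene)deca-4,8-dien-1-yl]-6,8-bis(methoxymethoxy)naphthalene-1,3-diol | Oc1c(Cl)c(O)c(CC(C/C=C(\C)CCC=C(C)C)=C(C)C)c2cc(OCOC)cc(OCOC)c12 | intermediate
15 | (4S)-2-chloro-3,4-dihydroxy-4-[(4E)-5,9-dimethyl-2-(propan-2-ylidene)deca-4,8-dien-1-yl]-6,8-bis(methoxymethoxy)naphthalen-1(4H)-one | O=C1C(Cl)=C(O)[C@](O)(CC(C/C=C(\C)CCC=C(C)C)=C(C)C)c2cc(OCOC)cc(OCOC)c12 | intermediate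
16 | (2S,4S)-2-chloro-4-hydroxy-2-methyl-4-[(4E)-5,9-dimethyl-2-(propan-2-ylidene)deca-4,8-dien-1-yl]-6,8-bis(methoxymethoxy)naphthalene-1,3(2H,4H)-dione | O=C1[C@](C)(Cl)C(=O)[C@](O)(CC(C/C=C(\C)CCC=C(C)C)=C(C)C)c2cc(OCOC)cc(OCOC)c12 | intermediate
17 | (2R,3S)-2-chloro-3-hydroxy-2-methyl-3-[(4E)-5,9-dimethyl-2-(propan-2-ylidene)deca-4,8-dien-1-yl]-6,8-bis(methoxymethoxy)-2,3-dihydronaphthalene-1,4-dione | O=C1[C@](C)(Cl)[C@](O)(CC(C/C=C(\C)CCC=C(C)C)=C(C)C)C(=O)c2cc(OCOC)cc(OCOC)c12 | intermediate
18 | (2R,3S)-2-chloro-3,6,8-trihydroxy-2-methyl-3-[(4E)-5,9-dimethyl-2-(propan-2-ylidene)deca-4,8-dien-1-yl]-2,3-dihydronaphthalene-1,4-dione | O=C1[C@](C)(Cl)[C@](O)(CC(C/C=C(\C)CCC=C(C)C)=C(C)C)C(=O)c2cc(O)cc(O)c12 | target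

Total step count: 12. Longest linear sequence: 11 steps (steps 1–4 and 6–12).

Steps most likely to fail

Step 9. The catalyst may discriminate the two faces of the ring poorly on a naphthalenediol that carries an extra hydroxyl and a chlorine, and uncatalysed or aerobic background oxidation may compete. The fallback sets out from 14 and comes back at 15. Oxidation of 14 with the same oxaziridine and Sc(OTf)3 but without the chiral ligand should give the racemic carbinol rac-2-chloro-3,4-dihydroxy-4-R*-6,8-bis(methoxymethoxy)naphthalen-1(4H)-one F1. This is resolved by preparative chromatography on a polysaccharide chiral stationary phase (resolution in place of asymmetric catalysis), and the 4S enantiomer is 15.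

Step 10. O-methylation may compete with C-methylation of the cyclic diketonate, and the anti facial selectivity may erode. The fallback sets out from 10 and comes back at 16; it installs the methyl group in the annulation and sets C2 by asymmetric chlorination instead of by methylation. The tandem condensation of step 7 is run with methyl propanoate and passes through the propionyl keto ester methyl 2-[(8E)-9,13-dimethyl-3-oxo-6-(propan-2-ylidene)tetradeca-8,12-dien-4-yl]-4,6-bis(methoxymethoxy)benzoate F2 (not isolated) to give 2-methyl-4-R*-6,8-bis(methoxymethoxy)naphthalene-1,3-diol F3. Enantioselective chlorinative dearomatisation at C2 with a cinchona-alkaloid-derived catalyst such as (DHQD)2PHAL and 1,3-dichloro-5,5-dimethylhydantoin should give (2R)-2-chloro-3-hydroxy-2-methyl-4-R*-6,8-bis(methoxymethoxy)naphthalen-1(2H)-one F4. Sc(III)–N,N′-dioxide-catalysed oxaziridine hydroxylation of its C3=C4 enol, with the chiral ligand directing attack to the face cis to CH3, then gives 16.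

Step 7. Proton transfer from the acyl donor or from the first-formed ketone may quench the benzylic carbanion, and ring closure through oxygen would lead to the isocoumarin instead of the C–C closed diol. The fallback sets out from 10 and comes back at 13, still forming both ring bonds in one operation. The benzylic lithium of 10 is added to (trimethylsilyl)ketene, which has no acidic hydrogen and gives directly the C2 carbanion as the α-silyl ketone enolate methyl 2-[(7E)-8,12-dimethyl-2-oxo-5-(propan-2-ylidene)-1-(trimethylsilyl)trideca-7,11-dien-3-yl]-4,6-bis(methoxymethoxy)benzoate F5 (not isolated). This closes onto the ester to give 4-R*-6,8-bis(methoxymethoxy)-2-(trimethylsilyl)naphthalene-1,3-diol F6 (not isolated), from which the liberated methoxide removes the silyl group to give 13.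

Further compounds
F1 | step 9 | rac-2-chloro-3,4-dihydroxy-4-[(4E)-5,9-dimethyl-2-(propan-2-ylidene)deca-4,8-dien-1-yl]-6,8-bis(methoxymethoxy)naphthalen-1(4H)-one | O=C1C(Cl)=C(O)C(O)(CC(C/C=C(\C)CCC=C(C)C)=C(C)C)c2cc(OCOC)cc(OCOC)c12
F2 | step 10 | methyl 2-[(8E)-9,13-dimethyl-3-oxo-6-(propan-2-ylidene)tetradeca-8,12-dien-4-yl]-4,6-bis(methoxymethoxy)benzoate (racemic) | COCOc1cc(C(CC(C/C=C(\C)CCC=C(C)C)=C(C)C)C(=O)CC)c(C(=O)OC)c(OCOC)c1
F3 | step 10 | 2-methyl-4-[(4E)-5,9-dimethyl-2-(propan-2-ylidene)deca-4,8-dien-1-yl]-6,8-bis(methoxymethoxy)naphthalene-1,3-diol | Cc1c(O)c(CC(C/C=C(\C)CCC=C(C)C)=C(C)C)c2cc(OCOC)cc(OCOC)c2c1O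
F4 | step 10 | (2R)-2-chloro-3-hydroxy-2-methyl-4-[(4E)-5,9-dimethyl-2-(propan-2-ylidene)deca-4,8-dien-1-yl]-6,8-bis(methoxymethoxy)naphthalen-1(2H)-one | O=C1[C@](C)(Cl)C(O)=C(CC(C/C=C(\C)CCC=C(C)C)=C(C)C)c2cc(OCOC)cc(OCOC)c12
F5 | step 7 | methyl 2-[(7E)-8,12-dimethyl-2-oxo-5-(propan-2-ylidene)-1-(trimethylsilyl)trideca-7,11-dien-3-yl]-4,6-bis(methoxymethoxy)benzoate (racemic) | COCOc1cc(C(CC(C/C=C(\C)CCC=C(C)C)=C(C)C)C(=O)C[Si](C)(C)C)c(C(=O)OC)c(OCOC)c1
F6 | step 7 | 4-[(4E)-5,9-dimethyl-2-(propan-2-ylidene)deca-4,8-dien-1-yl]-6,8-bis(methoxymethoxy)-2-(trimethylsilyl)naphthalene-1,3-diol | C[Si](C)(C)c1c(O)c(CC(C/C=C(\C)CCC=C(C)C)=C(C)C)c2cc(OCOC)cc(OCOC)c2c1O
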